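**Assumption:** the target is the trans-(2S,3R) isomer encoded by the given SMILES; silylating and methylating agents are treated as reagents and are not numbered.

## Retrosynthetic overview

1. Curlignan 22 ⇐ O-methylation and desilylation of the 7-hydroxy-2,3-dihydrobenzofuran 20.
2. Key disconnection: 20 ⇐ furan-tethered alkynyl ether 18 by a gold-catalysed furan–yne benzannulation. The sacrificial furan supplies C3a–C6 and the 7-oxygen; the ynol ether supplies C7, C7a and O1.
3. 18 ⇐ secondary alcohol 13 (O-vinylation, then bromination/elimination). 13 ⇐ Evans syn-aldol of furylacetyl imide 7 with vanillin acetate 8, which sets C2 and C3 together.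
4. 7 ⇐ Pd-catalysed arylation of the Reformatsky reagent of bromoacetyl imide 4 with methyl 5-bromofuran-3-carboxylate 5.
5. Ring order: the guaiacyl ring and the furan are bought; the benzene ring and the dihydrofuran ring are formed together in step 8, the only ring-forming step.

## Route

Step 1
Reactants: 1 (S)-4-benzyl-1,3-oxazolidin-2-one; 2 bromoacetyl bromide
Product: 4 (S)-4-benzyl-3-(bromoacetyl)-1,3-oxazolidin-2-one, via lithium oxazolidinide 3 (not isolated)
Conditions: n-BuLi (1.0 equiv), THF, −78 °C; then 2, −78 → 0 °C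
Reagents that add atoms: none
Why: N-acylation of the lithiated Evans auxiliary by the acid bromide (nucleophilic acyl substitution) is much faster at −78 °C than displacement of the primary alkyl bromide, and the auxiliary stereocentre is not involved.

Step 2
Reactants: 4 (S)-4-benzyl-3-(bromoacetyl)-1,3-oxazolidin-2-one; 5 methyl 5-bromofuran-3-carboxylate
Product: 7 (S)-4-benzyl-3-{[4-(methoxycarbonyl)furan-2-yl]acetyl}-1,3-oxazolidin-2-one, via Reformatsky zinc enolate 6 (not isolated)
Conditions: activated Zn dust, THF, rt; then 5, Pd(dba)2 (2 mol %), Q-Phos (2 mol %), THF, rt → 50 °C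
Reagents that add atoms: none
Why: Zinc insertion into the α-bromo imide gives a Reformatsky reagent whose Negishi-type Pd-catalysed α-arylation with the furyl bromide runs near room temperature, where the methyl ester and the imide survive and no stereocentre is formed.

Step 3
Reactants: 7 (S)-4-benzyl-3-{[4-(methoxycarbonyl)furan-2-yl]acetyl}-1,3-oxazolidin-2-one; 8 4-formyl-2-methoxyphenyl acetate (vanillin acetate)
Product: 11 (S)-4-benzyl-3-{(2R,3S)-3-(4-acetoxy-3-methoxyphenyl)-3-hydroxy-2-[4-(methoxycarbonyl)furan-2-yl]propanoyl}-1,3-oxazolidin-2-one, via Z-boron enolate 9 (not isolated), via boron aldolate 10 (not isolated)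
Conditions: Bu2BOTf (1.1 equiv), i-Pr2NEt (1.3 equiv), CH2Cl2, −78 → 0 °C; 8, −78 → 0 °C; pH 7 buffer, MeOH, 30% H2O2, 0 °C
Reagents that add atoms: none
Why: Evans syn-aldol reaction in which the Z-boron enolate reacts through a chair Zimmerman–Traxler transition state on the face opposite the benzyl group of the (S)-auxiliary, setting both new stereocentres at once as (2R,3S), the syn pattern that maps onto the 2,3-trans ring of the target.

Step 4
Reactants: 11 (S)-4-benzyl-3-{(2R,3S)-3-(4-acetoxy-3-methoxyphenyl)-3-hydroxy-2-[4-(methoxycarbonyl)furan-2-yl]propanoyl}-1,3-oxazolidin-2-one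
Product: 12 methyl 5-[(1S,2R)-1,3-dihydroxy-1-(4-hydroxy-3-methoxyphenyl)propan-2-yl]furan-3-carboxylate
Conditions: LiBH4 (4 equiv), H2O (1 equiv), THF, 0 °C; aqueous work-up
Reagents that add atoms: none
Why: Chemoselective hydride reduction (reductive removal of the auxiliary) takes the activated imide carbonyl to the primary alcohol faster than the conjugated methyl furoate reacts, the aryl acetate is reduced off in the same operation, and neither stereocentre can epimerise once the carbonyl is gone.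

Step 5
Reactants: 12 methyl 5-[(1S,2R)-1,3-dihydroxy-1-(4-hydroxy-3-methoxyphenyl)propan-2-yl]furan-3-carboxylate
Product: 13 methyl 5-[(1S,2R)-1-hydroxy-1-{3-methoxy-4-[(triisopropylsilyl)oxy]phenyl}-3-[(triisopropylsilyl)oxy]propan-2-yl]furan-3-carboxylate
Conditions: TIPSCl (2.2 equiv), imidazole (5 equiv), DMF, 0 °C → rt
Reagents that add atoms: chlorotri(propan-2-yl)silane (TIPSCl), CC(C)[Si](Cl)(C(C)C)C(C)C
Why: Silyl ether formation with the bulky TIPS chloride is selective for the phenol and the primary alcohol over the hindered secondary benzylic alcohol, which stays free for the next step.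

Step 6
Reactants: 13 methyl 5-[(1S,2R)-1-hydroxy-1-{3-methoxy-4-[(triisopropylsilyl)oxy]phenyl}-3-[(triisopropylsilyl)oxy]propan-2-yl]furan-3-carboxylate; 14 vinyl acetate
Product: 15 methyl 5-[(1S,2R)-1-(ethenyloxy)-1-{3-methoxy-4-[(triisopropylsilyl)oxy]phenyl}-3-[(triisopropylsilyl)oxy]propan-2-yl]furan-3-carboxylate
Conditions: [Ir(cod)Cl]2 (2 mol %), Na2CO3 (0.6 equiv), toluene, 100 °C
Reagents that add atoms: none
Why: Iridium-catalysed transfer vinylation from vinyl acetate converts the free secondary alcohol into its vinyl ether without breaking the C–O bond at the stereocentre, so configuration is retained.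

Step 7
Reactants: 15 methyl 5-[(1S,2R)-1-(ethenyloxy)-1-{3-methoxy-4-[(triisopropylsilyl)oxy]phenyl}-3-[(triisopropylsilyl)oxy]propan-2-yl]furan-3-carboxylate
Product: 18 methyl 5-[(1S,2R)-1-(ethynyloxy)-1-{3-methoxy-4-[(triisopropylsilyl)oxy]phenyl}-3-[(triisopropylsilyl)oxy]propan-2-yl]furan-3-carboxylate, via dibromide 16 (not isolated), via lithium acetylide 17 (not isolated)
Conditions: Br2 (1.0 equiv), CH2Cl2, −78 °C; then LDA (4 equiv), THF, −78 → −30 °C; sat. aq NaHCO3; used at once below rt
Reagents that add atoms: none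
Why: Bromination of the electron-rich enol ether followed by double dehydrobromination with an amide base (the classical enol ether to alkynyl ether sequence) gives the terminal ynol ether, LDA being chosen because unlike an alkyllithium it does not add to the methyl ester.

Step 8
Reactants: 18 methyl 5-[(1S,2R)-1-(ethynyloxy)-1-{3-methoxy-4-[(triisopropylsilyl)oxy]phenyl}-3-[(triisopropylsilyl)oxy]propan-2-yl]furan-3-carboxylate
Product: 20 methyl (2S,3R)-7-hydroxy-2-{3-methoxy-4-[(triisopropylsilyl)oxy]phenyl}-3-{[(triisopropylsilyl)oxy]methyl}-2,3-dihydro-1-benzofuran-5-carboxylate, via arene oxide 19 (not isolated)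
Conditions: Ph3PAuNTf2 (3 mol %), CH2Cl2 (0.02 M), 0 °C → rt
Reagents that add atoms: none
Why: Hashmi phenol synthesis (gold-catalysed intramolecular furan–yne reaction) in its alkynyl ether variant, in which the tether-bearing furan carbon attacks the gold-activated ynol ether at its oxygen-bearing carbon (5-exo), the furan opens and recloses through arene oxide 19, and oxygen-directed opening of that epoxide gives the 7-phenol, so that the benzene ring and the dihydrofuran ring are both created in this one operation while the two stereocentres, which take part in no bond change, are carried over unchanged.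

Step 9
Reactants: 20 methyl (2S,3R)-7-hydroxy-2-{3-methoxy-4-[(triisopropylsilyl)oxy]phenyl}-3-{[(triisopropylsilyl)oxy]methyl}-2,3-dihydro-1-benzofuran-5-carboxylate
Product: 21 methyl (2S,3R)-7-methoxy-2-{3-methoxy-4-[(triisopropylsilyl)oxy]phenyl}-3-{[(triisopropylsilyl)oxy]methyl}-2,3-dihydro-1-benzofuran-5-carboxylate
Conditions: MeI (3 equiv), K2CO3 (2 equiv), acetone, 40 °C
Reagents that add atoms: iodomethane, CI
Why: Williamson O-methylation of the only free phenol (SN2 on iodomethane) installs the 7-methoxy group while the silyl ethers and the methyl ester are inert to K2CO3 in acetone.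

Step 10
Reactants: 21 methyl (2S,3R)-7-methoxy-2-{3-methoxy-4-[(triisopropylsilyl)oxy]phenyl}-3-{[(triisopropylsilyl)oxy]methyl}-2,3-dihydro-1-benzofuran-5-carboxylate
Product: 22 curlignan, methyl (2S,3R)-2-(4-hydroxy-3-methoxyphenyl)-3-(hydroxymethyl)-7-methoxy-2,3-dihydro-1-benzofuran-5-carboxylate
Conditions: TBAF (2.5 equiv), AcOH (2.5 equiv), THF, 0 °C → rt
Reagents that add atoms: none
Why: Fluoride-mediated desilylation, buffered with acetic acid so that the liberated phenoxide does not open the benzylic ether, removes both TIPS groups and leaves the ester and both stereocentres untouched.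

## Compound list

1 | (S)-4-benzyl-1,3-oxazolidin-2-one | O=C1N[C@@H](Cc2ccccc2)CO1 | starting material
2 | bromoacetyl bromide | BrCC(Br)=O | starting material
3 | N-lithio derivative of 1 (formed in the flask) | O=C1OC[C@H](Cc2ccccc2)N1[Li] | intermediate
4 | (S)-4-benzyl-3-(bromoacetyl)-1,3-oxazolidin-2-one | O=C1OC[C@H](Cc2ccccc2)N1C(=O)CBr | intermediate
5 | methyl 5-bromofuran-3-carboxylate | COC(=O)c1coc(Br)c1 | starting material
6 | bromozinc (Reformatsky) enolate of 4, C-bound form (formed in the flask) | O=C1OC[C@H](Cc2ccccc2)N1C(=O)C[Zn]Br | intermediate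
7 | (S)-4-benzyl-3-{[4-(methoxycarbonyl)furan-2-yl]acetyl}-1,3-oxazolidin-2-one | COC(=O)c1coc(CC(=O)N2[C@@H](Cc3ccccc3)COC2=O)c1 | intermediate
8 | 4-formyl-2-methoxyphenyl acetate (vanillin acetate) | CC(=O)Oc1ccc(C=O)cc1OC | starting material
9 | Z-dibutylboron enolate of 7 (formed in the flask) | CCCCB(CCCC)O/C(=C\c1cc(C(=O)OC)co1)N1[C@@H](Cc2ccccc2)COC1=O | intermediate
10 | O-dibutylboryl aldolate of 11 (formed in the flask) | COC(=O)c1coc([C@@H]([C@H](OB(CCCC)CCCC)c2ccc(OC(C)=O)c(OC)c2)C(=O)N2[C@@H](Cc3ccccc3)COC2=O)c1 | intermediate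
11 | (S)-4-benzyl-3-{(2R,3S)-3-(4-acetoxy-3-methoxyphenyl)-3-hydroxy-2-[4-(methoxycarbonyl)furan-2-yl]propanoyl}-1,3-oxazolidin-2-one | COC(=O)c1coc([C@@H]([C@H](O)c2ccc(OC(C)=O)c(OC)c2)C(=O)N2[C@@H](Cc3ccccc3)COC2=O)c1 | intermediate
12 | methyl 5-[(1S,2R)-1,3-dihydroxy-1-(4-hydroxy-3-methoxyphenyl)propan-2-yl]furan-3-carboxylate | COC(=O)c1coc([C@@H]([C@H](O)c2ccc(O)c(OC)c2)CO)c1 | intermediate
13 | methyl 5-[(1S,2R)-1-hydroxy-1-{3-methoxy-4-[(triisopropylsilyl)oxy]phenyl}-3-[(triisopropylsilyl)oxy]propan-2-yl]furan-3-carboxylate | COC(=O)c1coc([C@@H]([C@H](O)c2ccc(O[Si](C(C)C)(C(C)C)C(C)C)c(OC)c2)CO[Si](C(C)C)(C(C)C)C(C)C)c1 | intermediate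
14 | vinyl acetate | CC(=O)OC=C | starting material
15 | vinyl ether of 13 (1S,2R) | COC(=O)c1coc([C@@H]([C@H](OC=C)c2ccc(O[Si](C(C)C)(C(C)C)C(C)C)c(OC)c2)CO[Si](C(C)C)(C(C)C)C(C)C)c1 | intermediate
16 | 1,2-dibromoethyl ether from 15, both epimers at CHBr (formed in the flask) | COC(=O)c1coc([C@@H]([C@H](OC(Br)CBr)c2ccc(O[Si](C(C)C)(C(C)C)C(C)C)c(OC)c2)CO[Si](C(C)C)(C(C)C)C(C)C)c1 | intermediate
17 | lithium acetylide of 18 (formed in the flask) | COC(=O)c1coc([C@@H]([C@H](OC#C[Li])c2ccc(O[Si](C(C)C)(C(C)C)C(C)C)c(OC)c2)CO[Si](C(C)C)(C(C)C)C(C)C)c1 | intermediate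
18 | methyl 5-[(1S,2R)-1-(ethynyloxy)-1-{3-methoxy-4-[(triisopropylsilyl)oxy]phenyl}-3-[(triisopropylsilyl)oxy]propan-2-yl]furan-3-carboxylate | COC(=O)c1coc([C@@H]([C@H](OC#C)c2ccc(O[Si](C(C)C)(C(C)C)C(C)C)c(OC)c2)CO[Si](C(C)C)(C(C)C)C(C)C)c1 | intermediate
19 | 6,7-arene oxide of 20, either epoxide face (formed in the flask) | COC(=O)C=1C2OC2C3=C(C=1)[C@H](CO[Si](C(C)C)(C(C)C)C(C)C)[C@@H](c1ccc(O[Si](C(C)C)(C(C)C)C(C)C)c(OC)c1)O3 | intermediate
20 | methyl (2S,3R)-7-hydroxy-2-{3-methoxy-4-[(triisopropylsilyl)oxy]phenyl}-3-{[(triisopropylsilyl)oxy]methyl}-2,3-dihydro-1-benzofuran-5-carboxylate | COC(=O)c1cc(O)c2c(c1)[C@H](CO[Si](C(C)C)(C(C)C)C(C)C)[C@@H](c1ccc(O[Si](C(C)C)(C(C)C)C(C)C)c(OC)c1)O2 | intermediate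
21 | methyl (2S,3R)-7-methoxy-2-{3-methoxy-4-[(triisopropylsilyl)oxy]phenyl}-3-{[(triisopropylsilyl)oxy]methyl}-2,3-dihydro-1-benzofuran-5-carboxylate | COC(=O)c1cc(OC)c2c(c1)[C@H](CO[Si](C(C)C)(C(C)C)C(C)C)[C@@H](c1ccc(O[Si](C(C)C)(C(C)C)C(C)C)c(OC)c1)O2 | intermediate
22 | curlignan, methyl (2S,3R)-2-(4-hydroxy-3-methoxyphenyl)-3-(hydroxymethyl)-7-methoxy-2,3-dihydro-1-benzofuran-5-carboxylate | COC(=O)c1cc(OC)c2c(c1)[C@H](CO)[C@@H](c1ccc(O)c(OC)c1)O2 | target

## Step count and risks

Total step count: 10. Longest linear sequence: 10 (steps 1–10; 5, 8 and 14 are bought and enter directly).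

**Most likely to fail, first: step 8.** The gold-activated ynol ether sits on a benzylic oxygen whose aryl ring carries a para silyloxy donor. Ionisation of that C–O bond or a sigmatropic shift of the ynol ether can compete with furan attack, and the ester-bearing furan is a weaker nucleophile than in simple cases. The fallback changes the electronic design of the substrate rather than the catalyst. It sets out from triol 12. Pivaloyl chloride in pyridine masks the phenol and the primary alcohol as electron-poor esters, giving bis-pivalate F1, whose aryl ring no longer stabilises a benzylic cation. Iridium-catalysed vinylation with 14 gives vinyl ether F2. Bromination and LDA elimination (pivalates have no α-hydrogen and resist LDA at −78 °C) give ynol ether F3. The gold cyclisation gives phenol F4, and MeI/K2CO3 gives methyl ether F5. NaOMe in MeOH then removes both pivalates and the sequence comes back to the route at 22.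

**Second: step 7.** Bromine has to pick the enol ether over the furan and the electron-rich arene, and the benzylic alkynyl ether is thermally labile. The fallback builds the ynol ether by the dichlorovinyl ether route instead. It sets out from 13. The methyl ester is cleaved with KOSiMe3 in THF to give acid F6, because a carboxylate is inert to n-BuLi whereas the ester is not. KH and trichloroethylene convert the alcohol into dichlorovinyl ether F7. n-BuLi (3.3 equiv, −78 → −40 °C) followed by a methanol quench gives the ynol ether as its lithium carboxylate F8. MeI in DMF in the same flask re-forms the methyl ester and the sequence comes back at 18, bypassing 15.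

**Third: step 2.** The Reformatsky reagent of an N-acyl oxazolidinone can self-condense, and its Pd-catalysed arylation is less established than that of ester zinc enolates. The fallback makes the furylacetic acid first and attaches the auxiliary afterwards. It sets out from 5. Pd-catalysed coupling with commercial (2-tert-butoxy-2-oxoethyl)zinc bromide gives tert-butyl ester F9. TFA gives acid F10. Pivaloyl chloride and Et3N give mixed anhydride F11, which acylates lithiated auxiliary 3 and comes back at 7.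

Further compounds
F1 | step 8 | methyl 5-[(1S,2R)-1-hydroxy-1-[3-methoxy-4-(pivaloyloxy)phenyl]-3-(pivaloyloxy)propan-2-yl]furan-3-carboxylate | COC(=O)c1coc([C@@H]([C@H](O)c2ccc(OC(=O)C(C)(C)C)c(OC)c2)COC(=O)C(C)(C)C)c1
F2 | step 8 | vinyl ether of F1 | COC(=O)c1coc([C@@H]([C@H](OC=C)c2ccc(OC(=O)C(C)(C)C)c(OC)c2)COC(=O)C(C)(C)C)c1
F3 | step 8 | ethynyl ether of F1 | COC(=O)c1coc([C@@H]([C@H](OC#C)c2ccc(OC(=O)C(C)(C)C)c(OC)c2)COC(=O)C(C)(C)C)c1
F4 | step 8 | methyl (2S,3R)-7-hydroxy-2-[3-methoxy-4-(pivaloyloxy)phenyl]-3-[(pivaloyloxy)methyl]-2,3-dihydro-1-benzofuran-5-carboxylate | COC(=O)c1cc(O)c2c(c1)[C@H](COC(=O)C(C)(C)C)[C@@H](c1ccc(OC(=O)C(C)(C)C)c(OC)c1)O2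
F5 | step 8 | methyl (2S,3R)-7-methoxy-2-[3-methoxy-4-(pivaloyloxy)phenyl]-3-[(pivaloyloxy)methyl]-2,3-dihydro-1-benzofuran-5-carboxylate | COC(=O)c1cc(OC)c2c(c1)[C@H](COC(=O)C(C)(C)C)[C@@H](c1ccc(OC(=O)C(C)(C)C)c(OC)c1)O2
F6 | step 7 | 5-[(1S,2R)-1-hydroxy-1-{3-methoxy-4-[(triisopropylsilyl)oxy]phenyl}-3-[(triisopropylsilyl)oxy]propan-2-yl]furan-3-carboxylic acid | OC(=O)c1coc([C@@H]([C@H](O)c2ccc(O[Si](C(C)C)(C(C)C)C(C)C)c(OC)c2)CO[Si](C(C)C)(C(C)C)C(C)C)c1
F7 | step 7 | (E)-1,2-dichlorovinyl ether of F6 | OC(=O)c1coc([C@@H]([C@H](O/C(Cl)=C\Cl)c2ccc(O[Si](C(C)C)(C(C)C)C(C)C)c(OC)c2)CO[Si](C(C)C)(C(C)C)C(C)C)c1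
F8 | step 7 | lithium carboxylate of the ethynyl ether of F6 | [Li+].[O-]C(=O)c1coc([C@@H]([C@H](OC#C)c2ccc(O[Si](C(C)C)(C(C)C)C(C)C)c(OC)c2)CO[Si](C(C)C)(C(C)C)C(C)C)c1
F9 | step 2 | tert-butyl [4-(methoxycarbonyl)furan-2-yl]acetate | COC(=O)c1coc(CC(=O)OC(C)(C)C)c1
F10 | step 2 | [4-(methoxycarbonyl)furan-2-yl]acetic acid | COC(=O)c1coc(CC(=O)O)c1
F11 | step 2 | [4-(methoxycarbonyl)furan-2-yl]acetic pivalic anhydride | COC(=O)c1coc(CC(=O)OC(=O)C(C)(C)C)c1
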